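Late in the noon run E lies flat near 0.02190 M, and late in the winter run near 0.01100 M. I read each flat stretch as a crossing, where E is made as fast as it goes. The midnight flask starts with E already charged, so I need to know how fast E goes.

| setting | noon | winter | midnight |
|---|---|---|---|
| L | 0.0800 M | 0.0400 M | 0.0800 M |
| G | 0.0880 M | 0.0880 M | 0.0880 M |
| X | 0.00400 M | 0.00400 M | 0.00400 M |
| E |  |  | 0.0240 M |
| time |  |  | 23 min |

| run | time / min | [E] / M |
|---|---|---|
| noon run | 3.3 | 0.0088 |
| noon run | 6.6 | 0.0140 |
| noon run | 9.9 | 0.0174 |
| noon run | 13 | 0.0188 |
| noon run | 16 | 0.0193 |
| noon run | 20 | 0.0218 |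
| noon run | 23 | 0.0220 |
| winter run | 3.3 | 0.0050 |
| winter run | 6.6 | 0.0066 |
| winter run | 9.9 | 0.0100 |
| winter run | 13 | 0.0095 |
| winter run | 16 | 0.0121 |
| winter run | 20 | 0.0103 |
| winter run | 23 | 0.0117 |

(readings scatter by 6 × 10⁻⁴ M)

- order of the initial rate in [L], near the charge of the noon run, the rate being that where two percent of its L are E (one fixed amount of E, the same in the runs compared)
- E in the midnight run at 23 min, as a share of the L charged

The noon run's first reading gives an average early making of r = 0.00267 M min⁻¹. The winter run, with half the L, gives 0.568 of that reading, so I take making as first order in L. The E standing at the level accounts for 27.4% of the L, so at most 72.6% of the L remains, and less if some E has been lost, which gives: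

clearance = r × L left / level = 0.0884 min⁻¹

This clearance ceiling is the largest first-order constant for the loss of E that I allow the noon run.

I treat the charged E as a load on top of the noon curve. If none of it goes, I get the roof:

(E at the last noon reading + charged E) / L charged = 57.5%

If it decays at the ceiling, I get the floor:

(E at the last noon reading + charged E × exp(−clearance × time)) / L charged = 31.4%

I cannot lower the roof by hand, since a dying catalyst could draw the same curves without any loss of E.

The forecast gives an order in L of 0.97 and a midnight share of 42%, on the ground that “Reversible L + G ⇌ E fits this”. That share is higher than my floor and lower than my roof.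

The flask gives an order of 1.0 and a share of 37.8%.

    X + L ⇌ XL, settled at all times (2.380 M⁻¹)
    XL + G → E + X + J (110.4 M⁻¹ min⁻¹)
    E + G → Q (0.8100 M⁻¹ min⁻¹)
    2 X ⇌ X2, settled at all times (306.0 M⁻¹)

E goes by reaction with G to Q: the simulated midnight run without that path reaches 79.8%, against 37.8% with it. At the noon charge, the pseudo-first-order constant of that loss, k2 times G, is 0.0713 min⁻¹, lower than my ceiling of 0.0884 min⁻¹. The winter run has the same G charged, and its simulated early rate of 0.0015 M min⁻¹ with its level sets a higher ceiling of 0.0962 min⁻¹.

(Readings and results were computed for substances that don't exist, noise included.)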